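## The problem

The target, (2S)-5,7,4'-trihydroxy-3'-methoxy-8-(3-methylbut-2-enyl)flavanone, is a chroman-4-one (rings A and C, fused through C4a and C8a) with a 4-hydroxy-3-methoxyphenyl ring B on C2 and a linear prenyl chain on C8. Without the prenyl group it is homoeriodictyol, a catalogue flavanone, so the only skeletal bond that really has to be made is C8–C1''. That bond is hard for positional reasons: in the phloroglucinol-type ring A both C6 (between the 5- and 7-hydroxyls) and C8 (between the 7-hydroxyl and O1) are strongly nucleophilic, three phenolic oxygens compete, and an allylic electrophile can bond through either terminus, so reagent control leads to C6-, C8-, O-, bis- and reverse-prenylated mixtures. C2 is the only stereocentre and nothing else in the molecule can direct it, so its (S) configuration has to come from a resolution, a chiral catalyst or an enzyme. It is also easily lost, because base opens ring C by a retro-oxa-Michael reaction (helped by the 4'-phenolate) to an achiral open-chain enone that recloses from both faces. The prenyl group beside the free 7-hydroxyl is the acid-sensitive counterpart: strong acid closes it onto O7 as a 2,2-dimethylchroman or hydrates the olefin, which argues against late acidic deprotections. The feature that opens a short way through is the (2S)-5,7-dihydroxychroman-4-one core itself: its C8–H, flanked by O1 and the 7-hydroxyl and para to the 5-hydroxyl, is the position that plant flavanone 8-dimethylallyltransferases prenylate in their natural substrates, and the one difference from those substrates, the 3'-methoxy group, lies on the remote ring B.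

## Retrosynthesis

The first cut is the C8–C1'' bond of target 5, giving (2S)-homoeriodictyol 2 and dimethylallyl diphosphate 4. The neighbouring cuts inside the heterocycle (O1–C8a, C4–C4a, C2–C1') would each need a separately built, regiodefined prenylated ring A. This cut removes only the five-carbon chain and leaves the whole flavanone, stereocentre included, untouched. Precursor 2 is an unprotected, known flavanone. The forward reaction must alkylate a free triphenol once, at C8 not C6, on carbon not oxygen, through the primary allylic carbon, at a pH that leaves C2 alone. That is asked of an aromatic prenyltransferase, not of a reagent.

Donor 4 is cut at its C1''–O bond to the primary allylic bromide 3, with the diphosphate unit supplied as a reagent. Phosphorylating the alcohol with activated phosphate would give mono-, di- and triphosphate together, whereas displacement of bromide by a preformed diphosphate installs the whole head group in one substitution. Compound 3 is a five-carbon catalogue chemical. The forward reaction must be an SN2 process at the primary carbon without allylic transposition, and the work-up must avoid acid.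

Flavanone 2 is not disconnected further. No bond is cut; the stereochemical problem is reduced to separating 2 from commercial racemic homoeriodictyol 1 on a chiral stationary phase. A de novo asymmetric synthesis of 2 would spend several steps on a skeleton that can be bought. The price is that at most half of 1 can become 2. This is accepted because 1 is purchased and the separation is a single physical operation that exposes C2 to neither base nor heat. The separation must give baseline resolution under slightly acidic, non-racemising elution.

## Roads not taken

Alternative 1: Ring C would be closed last at the O1–C8a bond.
- Forward step: the (S)-configured acyclic 1,3-diol aryl triflate A1, carrying the prenyl group, the triflate and two MOM ethers on ring A, would cyclise under zerovalent palladium (from Pd(OAc)2 and a bulky di-tert-butyl biaryl phosphine, with Cs2CO3) by intramolecular aryl ether formation to the flavan-4-ol tris(MOM) ether A2. Oxidation at C4 and removal of three MOM groups would follow.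
- Merits: C2 is set in the open chain by asymmetric chemistry of broad scope and is not touched by the closure, since the new bond is made at an aryl carbon. Ring C is never open in base once formed. The prenyl position is fixed by construction.
- Weak points: the triflate carbon of A1 sits between two ortho substituents on a very electron-rich ring, the least favourable case for oxidative addition, so triflate S–O cleavage by carbonate and β-hydride elimination from the palladium alkoxide can compete. A1 is a hexasubstituted benzene whose assembly re-poses the ring A regiochemistry and costs many steps. After A2 there remain an oxidation and an acidic triple deprotection beside a prenyl group ortho to the emerging 7-hydroxyl.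
- Comparison: this road is better in that it needs no enzyme, does not depend on an untested substrate tolerance and can be scaled by ordinary means. The chosen plan sets against it two linear steps from purchasable material, no protecting group, no acid at the end, and regiochemistry decided in the bond-forming event itself.

Alternative 2: Ring C would be closed at C4–C4a by intramolecular Friedel–Crafts acylation.
- Forward step: the (S)-3-aryl-3-aryloxypropanoic acid A3 (ring A as a 2-prenyl-3,5-bis(silyloxy)phenyl ether, ring B as its 4-acetate) would be activated with trifluoroacetic anhydride, or as the acid chloride with SnCl4 at low temperature, to give the protected flavanone A4. Desilylation and deacetylation would finish.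
- Merits: the closure is regiochemically unambiguous, because the only other ortho position carries the prenyl group. A4 already has the complete skeleton at the correct oxidation level.
- Weak points: the stereocentre of A3 is a benzylic aryl ether on an electron-rich arene, β to the acylium carbon, so ionisation or loss of the phenol threatens the configuration in the key step itself. The acidic medium meets a trisubstituted olefin next to an aryl silyl ether. Forming the aryl ether of A3 with inversion, from a hindered electron-rich phenol at a benzylic carbinol, invites partial racemisation. Fluoride desilylation of A4 is basic enough to open ring C.
- Comparison: it equals the chosen plan in securing C8 substitution and is better in not depending on a biocatalyst. It is worse in that C2 is endangered at three separate stages and the step count is several times higher; in the chosen plan C2, once resolved, meets only near-neutral water.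

Alternative 3: The C2–C1' bond and the stereocentre would be made together by conjugate arylation.
- Forward step: the 5,7-bis(MOM) 8-prenylchromone A5 and 3-methoxy-4-(methoxymethoxy)phenylboronic acid A6 would react under a chiral diene complex of monovalent rhodium prepared from [RhCl(C2H4)2]2 to give the tris(MOM) ether A7 of the target. Acid would then remove the MOM groups.
- Merits: it is the most convergent chemical route. The stereocentre is set catalytically, with a ligand available in either hand, without a resolution. The reaction class is established for chromones.
- Weak points: a chromone with two donor oxygens on ring A is a weak acceptor, so slow addition competes with protodeboronation of the electron-rich A6. A5 must first be built regioselectively, which moves the C6/C8 problem upstream instead of solving it. The final acidic removal of three MOM groups from A7 exposes the prenyl/7-hydroxyl pair to the conditions it tolerates least.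
- Comparison: this is the strongest alternative. In enantiocontrol by design, material economy at the stereocentre, scalability and access to analogues it is better than the chosen plan. The chosen plan sets against it brevity, the absence of protecting groups and of any acidic step, and regiochemistry decided in one event. Its price is a resolution that uses at most half of the flavanone and a membrane enzyme of modest throughput whose acceptance of 2 is inferred from close relatives.

Key step: step 3

Assumption: commercial homoeriodictyol is taken to be the racemate; material already enriched in the (2S) form would only lighten step 1.
Assumption: compound 4 is drawn as the free acid but is made, stored and used as its trisammonium salt.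
Assumption: the prenyltransferase is a catalyst obtained by expressing a synthetic, codon-optimised gene in Saccharomyces cerevisiae and collecting the microsomal membranes; this is not counted as a synthetic step.

## Route

Step 1
Reactants: 1 racemic homoeriodictyol (5,7,4'-trihydroxy-3'-methoxyflavanone)
Product: 2 (2S)-homoeriodictyol
Conditions: preparative chiral HPLC, immobilised amylose tris(3,5-dimethylphenylcarbamate) on silica, n-hexane/EtOH/HCO2H 70:30:0.1, 25 °C; fractions evaporated below 30 °C
Reagents that add atoms: none
Why: Resolution of enantiomers on a polysaccharide chiral stationary phase, routine for flavanones; no bond is made or broken and the slightly acidic eluent keeps the base-labile C2 centre fixed. The fraction showing the circular dichroism pattern established for (2S)-flavanones (negative band near 290 nm, positive near 330 nm) is taken as 2. The other fraction, holding the (2R) antipode, is set aside and not carried on.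

Step 2
Reactants: 3 prenyl bromide (1-bromo-3-methylbut-2-ene)
Product: 4 dimethylallyl diphosphate (3-methylbut-2-en-1-yl diphosphate), as trisammonium salt
Conditions: (nBu4N)3HP2O7 (2 equiv), MeCN, 0 °C to rt, argon; then Dowex 50WX8 (NH4+ form), 25 mM NH4HCO3 in 2% iPrOH/H2O; lyophilisation; cellulose chromatography (iPrOH/MeCN/0.1 M NH4HCO3)
Reagents that add atoms: tris(tetra-n-butylammonium) hydrogen diphosphate, CCCC[N+](CCCC)(CCCC)CCCC.CCCC[N+](CCCC)(CCCC)CCCC.CCCC[N+](CCCC)(CCCC)CCCC.OP(=O)([O-])OP(=O)([O-])[O-]
Why: SN2 displacement of a primary allylic bromide by the diphosphate anion in dry acetonitrile, the standard halide-displacement synthesis of allylic diphosphates; the tetraalkylammonium counter-ion keeps the nucleophile soluble and reactive, and exchange to the ammonium form in mildly basic buffer avoids acid-catalysed ionisation of the product.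

Step 3
Reactants: 2 (2S)-homoeriodictyol; 4 dimethylallyl diphosphate (trisammonium salt)
Product: 5 (2S)-8-prenylhomoeriodictyol, i.e. (2S)-5,7,4'-trihydroxy-3'-methoxy-8-(3-methylbut-2-enyl)flavanone (target)
Conditions: yeast microsomes carrying recombinant Sophora flavescens flavanone 8-dimethylallyltransferase, 4 (2 equiv, in portions), MgCl2 (10 mM), dithiothreitol (1 mM), Tris-HCl pH 7.5, DMSO (2% v/v), 30 °C, dark; EtOAc extraction, reversed-phase (C18) chromatography
Reagents that add atoms: none
Why: Enzymatic Friedel–Crafts-type prenyl transfer by a membrane-bound aromatic prenyltransferase; the closest known reaction is the C8 dimethylallylation of (2S)-naringenin and other flavanones by this enzyme class, from whose substrates 2 differs only in ring B. The magnesium-bound diphosphate of 4 is anchored by the aspartate-rich motifs of the enzyme, ionisation gives a dimethylallyl cation paired with diphosphate above ring A, C8 attacks through the primary carbon C1'', and the Wheland intermediate loses the C8 proton, so the C8–C1'' bond forms and ring A rearomatises. No ring is closed and no stereocentre is created; C2 should be carried through because the buffer is near neutral and the incubation short. The step needs C8 over C6, carbon over oxygen, linear over reverse attachment, and one prenyl group instead of two. None of these follows from the intrinsic reactivity of 2; all are imposed by the binding pose of the (2S)-5,7-dihydroxychroman-4-one core, which 2 shares with the natural substrates. The 3'-methoxy group lies on ring B, far from the reacting carbon, where flavanones with a 3',4'-dioxygenated ring B are accepted by this enzyme class. The preference of the enzyme for (2S)-flavanones should additionally disfavour any (2R) material that arises in the buffer.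

## Compound list

1 | racemic homoeriodictyol (5,7,4'-trihydroxy-3'-methoxyflavanone) | COc1cc(C2CC(=O)c3c(O)cc(O)cc3O2)ccc1O | starting material
2 | (2S)-homoeriodictyol | COc1cc([C@@H]2CC(=O)c3c(O)cc(O)cc3O2)ccc1O | intermediate
3 | prenyl bromide (1-bromo-3-methylbut-2-ene) | CC(C)=CCBr | starting material
4 | dimethylallyl diphosphate, used as trisammonium salt (SMILES of the parent acid) | CC(C)=CCOP(=O)(O)OP(=O)(O)O | intermediate
5 | (2S)-8-prenylhomoeriodictyol, CNP0266453.1 | COc1cc([C@@H]2CC(=O)c3c(O)cc(O)c(CC=C(C)C)c3O2)ccc1O | target

## Step count and risks

Total step count: 3.
Longest linear sequence: 2 steps (1 → 2 → 5 by steps 1 and 3; the donor branch 3 → 4 → 5 by steps 2 and 3 is equally long).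

**Step 3 (key step).**
- What may go wrong: slow or absent turnover if the 3'-methoxy-4'-hydroxy ring B binds poorly; slippage of regiocontrol towards C6 if the substrate sits differently in the pocket; gradual erosion of configuration at C2 through ring opening in the aqueous buffer, more so if a more alkaline buffer is needed for a useful rate; low volumetric productivity of a membrane enzyme, limiting scale.
- Fallback: a chemical para-Claisen–Cope sequence, known for the parent flavanone, sets out from 2 and comes back to the route at 5. Acetylation of the two non-chelated phenols (Ac2O, pyridine, 0 °C) should give (2S)-7,4'-di-O-acetylhomoeriodictyol F1. Mitsunobu etherification of the chelated 5-hydroxyl with prenol (PPh3, diisopropyl azodicarboxylate, THF) should give (2S)-7,4'-di-O-acetyl-5-O-prenylhomoeriodictyol F2. Eu(fod)3-catalysed Claisen rearrangement to C6 followed by Cope rearrangement to C8 (CHCl3, 60 °C) should give (2S)-7,4'-di-O-acetyl-8-prenylhomoeriodictyol F3. Lipase-catalysed butanolysis of the two aryl acetates (immobilised Candida antarctica lipase B, n-butanol, tert-butyl methyl ether, 40 °C) should then give 5 without base or acid. The enantiomeric purity would be rechecked after the pyridine step and restored by chiral HPLC if needed.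

**Step 2.**
- What may go wrong: ionisation and hydrolysis of the allylic diphosphate during counter-ion exchange and chromatography; carry-over of excess inorganic diphosphate, which would sequester magnesium and inhibit the transferase in step 3.
- Fallback: setting out from 3 and coming back at 4, the head group is built one phosphate at a time and the diphosphate is never isolated. Displacement of bromide with tetra-n-butylammonium dihydrogen phosphate (MeCN) should give dimethylallyl phosphate F4. This is then phosphorylated by an isopentenyl phosphate kinase with ATP and MgCl2 directly in the prenylation buffer, so that 4 is generated in situ and consumed by the transferase.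

**Step 1.**
- What may go wrong: insufficient resolution or low loading of the polar triphenol on the chiral phase, and on-column racemisation if the eluent is not kept acidic, making throughput impractical; by design no more than half of the injected material can be collected as 2.
- Fallback: setting out from 1 and coming back at 2, the separation is replaced by an enzymatic ring closure that can convert all of the material. Brief heating of 1 in concentrated aqueous KOH and pouring into cold dilute HCl should precipitate homoeriodictyol chalcone F5. Recombinant chalcone isomerase (for example from Medicago sativa) in phosphate buffer pH 6.5 at 10 °C should close it to 2. The weak point is background non-enzymatic closure to racemate, which the low pH and temperature are meant to suppress.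

## Further compounds

F1 | step 3 | (2S)-7,4'-di-O-acetylhomoeriodictyol | COc1cc([C@@H]2CC(=O)c3c(O)cc(OC(C)=O)cc3O2)ccc1OC(C)=O
F2 | step 3 | (2S)-7,4'-di-O-acetyl-5-O-(3-methylbut-2-enyl)homoeriodictyol | COc1cc([C@@H]2CC(=O)c3c(OCC=C(C)C)cc(OC(C)=O)cc3O2)ccc1OC(C)=O
F3 | step 3 | (2S)-7,4'-di-O-acetyl-8-(3-methylbut-2-enyl)homoeriodictyol | COc1cc([C@@H]2CC(=O)c3c(O)cc(OC(C)=O)c(CC=C(C)C)c3O2)ccc1OC(C)=O
F4 | step 2 | dimethylallyl phosphate (3-methylbut-2-en-1-yl dihydrogen phosphate) | CC(C)=CCOP(=O)(O)O
F5 | step 1 | homoeriodictyol chalcone, (E)-1-(2,4,6-trihydroxyphenyl)-3-(4-hydroxy-3-methoxyphenyl)prop-2-en-1-one | COc1cc(/C=C/C(=O)c2c(O)cc(O)cc2O)ccc1O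
A1 | alternative 1 | (S)-1,3-diol aryl triflate: 2-[(3S)-1,3-dihydroxy-3-(3-methoxy-4-(methoxymethoxy)phenyl)propyl]-3,5-bis(methoxymethoxy)-6-(3-methylbut-2-enyl)phenyl triflate | COc1cc([C@@H](O)CC(O)c2c(OCOC)cc(OCOC)c(CC=C(C)C)c2OS(=O)(=O)C(F)(F)F)ccc1OCOC
A2 | alternative 1 | (2S)-8-prenylflavan-4-ol tris(methoxymethyl) ether, either configuration at C4 | COc1cc([C@@H]2CC(O)c3c(OCOC)cc(OCOC)c(CC=C(C)C)c3O2)ccc1OCOC
A3 | alternative 2 | (3S)-3-(4-acetoxy-3-methoxyphenyl)-3-[3,5-bis(tert-butyldimethylsilyloxy)-2-(3-methylbut-2-enyl)phenoxy]propanoic acid | COc1cc([C@H](CC(=O)O)Oc2cc(O[Si](C)(C)C(C)(C)C)cc(O[Si](C)(C)C(C)(C)C)c2CC=C(C)C)ccc1OC(C)=O
A4 | alternative 2 | (2S)-8-prenylhomoeriodictyol 5,7-bis(tert-butyldimethylsilyl) ether 4'-acetate | COc1cc([C@@H]2CC(=O)c3c(O[Si](C)(C)C(C)(C)C)cc(O[Si](C)(C)C(C)(C)C)c(CC=C(C)C)c3O2)ccc1OC(C)=O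
A5 | alternative 3 | 5,7-bis(methoxymethoxy)-8-(3-methylbut-2-enyl)chromen-4-one | O=c1ccoc2c(CC=C(C)C)c(OCOC)cc(OCOC)c12
A6 | alternative 3 | 3-methoxy-4-(methoxymethoxy)phenylboronic acid | COCOc1ccc(B(O)O)cc1OC
A7 | alternative 3 | (2S)-8-prenylhomoeriodictyol tris(methoxymethyl) ether | COc1cc([C@@H]2CC(=O)c3c(OCOC)cc(OCOC)c(CC=C(C)C)c3O2)ccc1OCOC
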